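Watch the reagent, not the substrate, in this flask: one figure, the reagent each lost substrate costs, tells you roughly where it stops.

all flasks: substrate 0.050 M
- winter: reagent 0.80 equiv; the very flask that is asked about, followed so far
- dawn: reagent 1.2 equiv; run made earlier
- flask: reagent 0.800 equiv; time 1.0 h

- winter (time / min: substrate / %, mono adduct / %, bis adduct / %): 1.00: 100, 2, 1; 2.00: 96, 3, 0; 5.00: 91, 7, 3; 12.0: 81, 11, 7
- dawn (time / min: substrate / %, mono adduct / %, bis adduct / %): 8.00: 83, 14, 4; 20.0: 69, 19, 7; 40.0: 53, 19, 9; 60.0: 47, 18, 11

(scatter of a reading: 1.5 percentage points)

* substrate at 1.0 h, in percent of the substrate charged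
* mono adduct at 1.0 h, in percent of the substrate charged
* bis adduct at 1.0 h, in percent of the substrate charged
* tris adduct at 1.0 h, in percent of the substrate charged



Both runs start at the same c(substrate), and dawn over its first 8.00 min loses substrate 1.34 times as fast as winter, this very flask so far, over its first 12.0 min, on 1.50 times the reagent. That is only a reading, but it is near enough for you to take the rate as first order in c(reagent).

Now turn the question round. For this flask to empty its substrate, each substrate lost could cost at most 0.800 reagent, yet it takes at least one. In dawn's last reading 24.0 % of the substrate is unseen. Book that as tris adduct at 3 reagent each, with mono adduct at one and bis adduct at two, and 2.11 reagent go per substrate lost: the reagent cost. That is 2.64 times what emptying allows, so reagent is the limiting reagent, and I expect the flask to stop near substrate 62.1 %.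

At winter's opening pace that distance takes 23.9 min. The pace falls with c(reagent), so, if you pretend c(substrate) stays steady, the distance left shrinks by a factor e in each such period. For 1.0 h I commit to substrate 65.2 %.

The forecast, lower than mine on substrate, gives substrate 61 %, mono adduct 19 %, bis adduct 10 % and tris adduct 10 %, holding that “reagent nearly runs out once substrate reaches about 60%”.

The flask gives substrate 59.9 %, mono adduct 19.6 %, bis adduct 6.43 % and tris adduct 4.74 %.

    substrate + reagent → mono adduct (k = 0.00760 /M/s)
    reagent + mono adduct → bis adduct (k = 0.0220 /M/s)
    reagent + bis adduct → tris adduct (k = 0.0220 /M/s)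
    reagent + tris adduct → tetra adduct (k = 0.0120 /M/s)
    bis adduct → over-reaction product A (k = 1.60 × 10⁻⁷ /s)
    bis adduct → over-reaction product B (k = 4.20 × 10⁻⁴ /s)

At 1.00 h, with 15 % of its reagent left, this flask's reagent cost comes to 1.70, lower than dawn's reading, and at that same time the neighbour flask with 3.20 equiv of reagent shows 3.05, with substrate at 14 % and 18 % of its reagent left. At 1.00 h this flask's bis adduct goes to over-reaction product B 3.2 times as fast as to tris adduct, against 0.71 at 0.246 h, and over-reaction product B stands at 7.91 % beside tris adduct at 4.74 %.

Readings and results are calculated with made-up constants, and the scatter is random.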